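## Retrosynthetic overview
1. Ring atoms follow the SMILES. C1 is the ring C=O beside the carbinol, C2 the acyl-bearing carbon, C3 the enol carbon, C4 and C5 the CH2 groups, and C6 the (S)-carbinol.
2. 10 ⇒ 8 by opening C2–C3. The carbocycle is an isomer of a γ-lactone that carries a 1,3-diketone (Dieckmann-type acyl transfer, last step).
3. 8 ⇒ 5 + 6 by opening C1–C2, a crossed Claisen condensation of nonadecan-2-one with a lactone ester.
4. 5 ⇒ 1 + 2 by opening C5–C6 (key step). A propanoate homoenolate (d3) adds to the glyoxylate aldehyde (a1), two carbons that are both electrophilic by nature, in a catalytic enantioselective reaction that sets C6.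
5. Ring order: the γ-lactone forms first (step 1). The six-membered carbocycle forms second (step 3), as the lactone is consumed.

Assumption: the SMILES shows one enol tautomer of freely equilibrating (S)-4-hydroxy-2-octadecanoylcyclohexane-1,3-dione, and the facial sense in step 1 is extrapolated from other aldehydes, so the (1S,2S) ligand would be used if ethyl glyoxylate binds the other way round.

## Route

**Step 1**
Reactants: 1 [(1-ethoxycyclopropyl)oxy]trimethylsilane; 2 ethyl glyoxylate (monomer, freshly cracked from the toluene solution)
Product: 5 ethyl (2S)-5-oxooxolane-2-carboxylate, via zinc homoenolate 3 (not isolated), via hydroxy diester 4 (not isolated)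
Conditions: 1 (3.0 equiv), ZnCl2 (1.5 equiv), Et2O, rt, 1 h, then Me3SiCl and Et2O off in vacuo; toluene, Ti(OtBu)4 (1.5 equiv), (1R,2R)-1,2-bis(trifluoromethanesulfonamido)cyclohexane (10 mol%), slow addition of 2 (1.0 equiv), −40 to −20 °C; 1 M HCl; crude, p-TsOH (2 mol%), toluene, 80 °C, −EtOH
Reagents that add atoms: zinc dichloride, Cl[Zn]Cl (its zinc stays only in intermediate 3)
Why: Proposed new method: ZnCl2 opens the siloxycyclopropane to the Nakamura–Kuwajima zinc homoenolate 3, whose carbon C5 would be the electrophilic β-carbon of an acrylate, and this carbon is joined to the equally electrophilic aldehyde carbon C6 of 2 (asymmetric homoaldol, homo-Reformatsky type); freed of Me3SiCl, chelated 3 is barely reactive toward aldehydes, so the open channel should be alkyl transfer through titanium to the aldehyde held by the strongly Lewis acidic chiral titanium bis(sulfonamide) catalyst formed from the ligand and Ti(OtBu)4, which with the (1R,2R) ligand delivers alkyl groups to the Si face of RCHO and here gives (S)-4 (CO2Et outranks the incoming CH2); Ti(OtBu)4 has no carbinol hydrogen for a Meerwein–Ponndorf–Verley reduction of 2 and transesterifies slowly, and acid then closes 4 to the γ-lactone without touching C6; the closest known reaction types are the bis(sulfonamide)/titanium tetraalkoxide-catalysed enantioselective addition of functionalised dialkylzincs to aldehydes and the racemic addition of zinc or alkoxytitanium homoenolates to aldehydes.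

**Step 2**
Reactants: 5 ethyl (2S)-5-oxooxolane-2-carboxylate; 6 nonadecan-2-one
Product: 8 1-[(2S)-5-oxooxolan-2-yl]icosane-1,3-dione, via lithium enolate 7 (not isolated)
Conditions: 6 (2.1 equiv), commercial LiN(iPr)2 (2.1 equiv), THF, −78 °C, 45 min; 5 (1.0 equiv), −78 °C, 1 h; cold 1 M HCl
Reagents that add atoms: lithium diisopropylamide LiN(iPr)2, [Li+].CC(C)[N-]C(C)C (its lithium stays only in intermediate 7)
Why: Crossed Claisen condensation in which the kinetic terminal enolate attacks the exocyclic ester, made more electrophilic than the lactone carbonyl by its α-acyloxy group (the preference that lets NaBH4 reduce only this ester); the second equivalent of 7 converts the product at once into its inert diketonate, and C6 keeps its configuration because addition at −78 °C outruns deprotonation of C6–H, while minor attack at the lactone carbonyl would be harmless since it leads to the same ring closure in step 3.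

**Step 3**
Reactants: 8 1-[(2S)-5-oxooxolan-2-yl]icosane-1,3-dione
Product: 10 (6S)-3,6-dihydroxy-2-octadecanoylcyclohex-2-en-1-one, via methyl ester 9 (not isolated)
Conditions: NaOMe (2.5 equiv), MeOH/THF 1:1, Ar, 0 to 40 °C; 1 M HCl to pH 2; recrystallisation
Reagents that add atoms: sodium methoxide NaOMe, [Na+].[O-]C (its methoxy group stays only in intermediate 9)
Why: Alkoxide-induced lactone-to-carbocycle acyl transfer (Dieckmann condensation, Lacey–Dieckmann type), in which methoxide reversibly opens the lactone to 9, the diketonate carbon C2 closes onto the ester C3 (6-exo-trig), and the far more acidic triketone enolate acts as the thermodynamic sink; no bond at C6 is broken, and C6–H, lying next to a delocalised anion, is too weakly acidic to epimerise, so (S) is retained.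

## Compound list
1 | [(1-ethoxycyclopropyl)oxy]trimethylsilane | CCOC1(CC1)O[Si](C)(C)C | starting material
2 | ethyl glyoxylate (ethyl 2-oxoacetate) | CCOC(=O)C=O | starting material
3 | bis(3-ethoxy-3-oxopropyl)zinc (zinc homoenolate of ethyl propanoate) | CCOC(=O)CC[Zn]CCC(=O)OCC | intermediate
4 | diethyl (2S)-2-hydroxypentanedioate | CCOC(=O)CC[C@H](O)C(=O)OCC | intermediate
5 | ethyl (2S)-5-oxooxolane-2-carboxylate | CCOC(=O)[C@@H]1CCC(=O)O1 | intermediate
6 | nonadecan-2-one | CCCCCCCCCCCCCCCCCC(C)=O | starting material
7 | lithium nonadec-1-en-2-olate | CCCCCCCCCCCCCCCCCC(=C)[O-].[Li+] | intermediate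
8 | 1-[(2S)-5-oxooxolan-2-yl]icosane-1,3-dione | CCCCCCCCCCCCCCCCCC(=O)CC(=O)[C@@H]1CCC(=O)O1 | intermediate
9 | methyl (4S)-4-hydroxy-5,7-dioxotetracosanoate | CCCCCCCCCCCCCCCCCC(=O)CC(=O)[C@@H](O)CCC(=O)OC | intermediate
10 | (6S)-3,6-dihydroxy-2-octadecanoylcyclohex-2-en-1-one (CNP0110148.1) | CCCCCCCCCCCCCCCCCC(=O)C1=C(O)CC[C@H](O)C1=O | target

## Step count and risks
Total step count: 3. Longest linear sequence: 3.

**Most likely to fail: step 1.** The chelated homoenolate may transfer too slowly. Alternatively, the very reactive glyoxylate may be attacked through an achiral alkoxytitanium pathway, which would lower the ee, or it may oligomerise. The fallback sets out from 3 and comes back at 4. It keeps the homoenolate C5–C6 bond formation but sets the stereocentre in a separate step. Compound 3 is acylated with ethyl chlorooxoacetate under PdCl2(PPh3)2 (2 mol%) in Et2O at rt to give diethyl 2-oxopentanedioate F1. The keto group of F1 is then hydrogenated over Pt/Al2O3 modified with cinchonine (H2, 40 bar, AcOH, Orito-type hydrogenation). This gives 4, which is lactonised to 5 as before.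

**Second: step 3.** Methoxide may cleave 8 or 9 by retro-Claisen reaction, and closure may be slow. C6 may partly epimerise, and unreacted 9 may cyclodehydrate to a furanone on acidification. The fallback sets out from 4 (isolated instead of lactonised) and comes back at 10. It closes the ring at C1–C2 on an acyclic, O-protected substrate.
- TBSCl and imidazole in DMF give diethyl (2S)-2-[(tert-butyldimethylsilyl)oxy]pentanedioate F2.
- Enolate 7 (2.1 equiv, THF, −78 to −40 °C) acylates at the unhindered ester to give ethyl (2S)-2-[(tert-butyldimethylsilyl)oxy]-5,7-dioxotetracosanoate F3.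
- KOtBu (2.2 equiv, THF, 0 °C) effects the Dieckmann closure to (6S)-6-[(tert-butyldimethylsilyl)oxy]-3-hydroxy-2-octadecanoylcyclohex-2-en-1-one F4.
- HF·pyridine in THF removes the silyl group to give 10.

**Third: step 2.** The hard enolate may deprotonate C6–H and cause racemisation. It may contain some internal regioisomer, or it may attack the lactone. The fallback sets out from 5 and comes back at 8. It replaces the hard enolate and ester pair by soft enolisation with an activated acyl donor.
- 2 M HCl at reflux, followed by concentration, gives (2S)-5-oxooxolane-2-carboxylic acid F5.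
- 1H-Benzotriazole and SOCl2 in CH2Cl2 give (5S)-5-(1H-benzotriazole-1-carbonyl)oxolan-2-one F6.
- F6 C-acylates 6 under MgBr2·OEt2 and iPr2NEt in CH2Cl2 at rt to give 8.

## Further compounds
F1 | step 1 | diethyl 2-oxopentanedioate | CCOC(=O)CCC(=O)C(=O)OCC
F2 | step 3 | diethyl (2S)-2-[(tert-butyldimethylsilyl)oxy]pentanedioate | CCOC(=O)CC[C@H](O[Si](C)(C)C(C)(C)C)C(=O)OCC
F3 | step 3 | ethyl (2S)-2-[(tert-butyldimethylsilyl)oxy]-5,7-dioxotetracosanoate | CCCCCCCCCCCCCCCCCC(=O)CC(=O)CC[C@H](O[Si](C)(C)C(C)(C)C)C(=O)OCC
F4 | step 3 | (6S)-6-[(tert-butyldimethylsilyl)oxy]-3-hydroxy-2-octadecanoylcyclohex-2-en-1-one | CCCCCCCCCCCCCCCCCC(=O)C1=C(O)CC[C@H](O[Si](C)(C)C(C)(C)C)C1=O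
F5 | step 2 | (2S)-5-oxooxolane-2-carboxylic acid | OC(=O)[C@@H]1CCC(=O)O1
F6 | step 2 | (5S)-5-(1H-benzotriazole-1-carbonyl)oxolan-2-one | O=C(n1nnc2ccccc12)[C@@H]3CCC(=O)O3
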